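**Plan**

1. Numbering (labdane type): ring A = C1–C5 and C10; ring B = C5–C10; C17 = CH2 on C8; C18 = CH2OH and C19 = CH3 on C4; C20 = CH3 on C10; chain C11–C16 on C9 (CH3 on C13, OH on C15), butenolide closed on C16; alpha = face of H5, beta = face of C20.
2. Enabling feature: ring B carries oxygen on C6, the exocyclic C8=C17 methylene and the quaternary C10, which is the retron of a [4+2] addition of a 2-oxy-diene C7=C6–C5=C10 to the C8=C9 bond of an allene. O-18 lies 1,4 to C6, so it can be tied to C6 as a five-membered cyclic enol ether that locks the diene s-cis and later hydrolyses to the 18-OH and the C6 carbonyl.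
3. Retrosynthetic cuts: C15–C16 (vinylogous aldol with a 4-methyl-2-silyloxyfuran); C14–C15 and C13–CH3 (alkyne carboalumination, formaldehyde); C11–C12 (alkylation of a C11 triflate); C7–C8 and C9–C10 together (Diels–Alder with ethyl buta-2,3-dienoate); C6=C7 (lactone methylenation); C5–C6 (carbonylative lactonisation of a ring A vinyl triflate).
4. Forward order: ring A with C4 set, then the bicyclic butenolide, then the dienyl ether, then ring B in one step. The chain is grown from C11 while the enol ether masks O-18 and C6; hydrolysis, C6 reduction, enal formation and the hydroxy-butenolide come last, and no protected intermediate is isolated.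
5. Stereochemistry: C4 from the L-valine auxiliary; C10 from C4 (the C19 methyl screens one diene face); C9 by kinetic protonation of the ester dienolate anti to C20; C5 by alpha-face protonation (trans-decalin); C6 by thermodynamically controlled SmI2 reduction; 13E by syn-carboalumination; C15 and C16 by the Ti(OiPr)4/(R)-BINOL-catalysed aldol.

Key step: step 8

Remark: L-valine tert-butyl ester is used as the free base (liberated from the commercial hydrochloride); decalin names use the ring locants of the plan, and where a product is an epimer mixture at a centre that is reset later its SMILES leaves that centre open.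

**Route**

Step 1
Reactants: 1 ethyl 2-oxocyclohexane-1-carboxylate; 2 L-valine tert-butyl ester [tert-butyl (2S)-2-amino-3-methylbutanoate]
Product: 3 ethyl 2-{[(2S)-1-tert-butoxy-3-methyl-1-oxobutan-2-yl]amino}cyclohex-1-ene-1-carboxylate (chiral enamino ester)
Conditions: TsOH·H2O (cat.), toluene, reflux, Dean–Stark
Reagents that add atoms: none
Why: Acid-catalysed condensation of the beta-keto ester with the primary amine gives the hydrogen-bonded enamino ester needed for the chiral-enamine alkylation, the only stereocentre being the one brought in by L-valine.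

Step 2
Reactants: 3 chiral enamino ester
Product: 5 ethyl (1R)-1-methyl-2-oxocyclohexane-1-carboxylate, via alkylated imine 4 (not isolated)
Conditions: LDA (commercial solution), toluene, HMPA (1 equiv), −78 °C; MeI, −78 to −40 °C; then 1 M HCl, 0 °C
Reagents that add atoms: iodomethane CI; water O
Why: Asymmetric alkylation of a lithiated chiral enamine (auxiliary-controlled enolate alkylation), in which the chelated lithio-enamine is held rigid by the isopropyl and tert-butyl ester groups, the external ligand (HMPA as the working choice, an ether if a trial shows the opposite sense) decides which face stays open so that the R quaternary centre (C4 of the target) is formed, and acid hydrolysis of the imine returns the auxiliary.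

Step 3
Reactants: 5 ethyl (1R)-1-methyl-2-oxocyclohexane-1-carboxylate
Product: 6 ethyl (1R)-1,3-dimethyl-2-oxocyclohexane-1-carboxylate (both C3 epimers)
Conditions: LDA, THF, −78 °C; MeI, −78 to 0 °C
Reagents that add atoms: iodomethane CI
Why: Kinetic enolate alkylation at the only enolisable position (the other alpha carbon is quaternary), the new centre becoming sp2 in step 4 so that its configuration does not matter.

Step 4
Reactants: 6 ethyl (1R)-1,3-dimethyl-2-oxocyclohexane-1-carboxylate
Product: 7 ethyl (1R)-1,3-dimethyl-2-{[(trifluoromethyl)sulfonyl]oxy}cyclohex-2-ene-1-carboxylate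
Conditions: KHMDS, THF, −78 to 0 °C; PhNTf2, −78 °C to rt
Reagents that add atoms: N-phenylbis(trifluoromethanesulfonimide) O=S(=O)(N(c1ccccc1)S(=O)(=O)C(F)(F)F)C(F)(F)F
Why: Enol triflate formation from the potassium enolate, which can form only toward the methyl-bearing carbon, gives the tetrasubstituted vinyl triflate C5(OTf)=C10.

Step 5
Reactants: 7 vinyl triflate ester
Product: 8 [(1S)-1,3-dimethyl-2-{[(trifluoromethyl)sulfonyl]oxy}cyclohex-2-en-1-yl]methanol
Conditions: DIBAL-H (i-Bu2AlH, 2.5 equiv), CH2Cl2, −78 to 0 °C; aqueous potassium sodium tartrate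
Reagents that add atoms: none
Why: Hydride reduction of the ester to the primary alcohol (the future O-18) with DIBAL-H, which leaves vinyl triflates untouched at low temperature.

Step 6
Reactants: 8 hydroxymethyl vinyl triflate
Product: 9 (3aR)-3a,7-dimethyl-3a,4,5,6-tetrahydro-2-benzofuran-1(3H)-one (bicyclic butenolide whose lactone carbon is C6)
Conditions: Pd(PPh3)4 (5 mol%), CO (1 atm), Et3N, LiCl, MeCN, 65 °C
Reagents that add atoms: carbon monoxide [C-]#[O+]
Why: Palladium-catalysed carbonylative lactonisation of a hydroxy vinyl triflate, in which oxidative addition to zerovalent palladium, CO insertion and capture of the acyl palladium by the neighbouring alcohol close the five-membered unsaturated lactone and bring in C6.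

Step 7
Reactants: 9 bicyclic butenolide
Product: 10 (3aR)-3a,7-dimethyl-1-methylidene-1,3,3a,4,5,6-hexahydro-2-benzofuran (cyclic dienyl ether C7=C6(O)–C5=C10)
Conditions: Cp2TiMe2 (2.5 equiv), toluene, 70 °C, dark; filtration through basic alumina (pentane, 1% Et3N); used at once
Reagents that add atoms: dimethyltitanocene Cp2TiMe2 [CH3-].[CH3-].[Ti+4].c1cc[cH-]c1.c1cc[cH-]c1
Why: Petasis methylenation of a lactone carbonyl under non-acidic conditions converts C6=O into the exocyclic enol ether C6=C7 and gives the s-cis-locked 2-oxy-diene, which cannot aromatise to a furan because C4 is quaternary, and no stereocentre is touched.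

Step 8
Reactants: 10 cyclic dienyl ether; 11 ethyl buta-2,3-dienoate
Product: 12 ethyl (2aR,5aR)-2a,5a-dimethyl-7-methylidene-2a,3,4,5,5a,6,7,8-octahydro-2H-naphtho[1,8-bc]furan-6-carboxylate (tricyclic enol ether ester as a mixture of epimers at the ester-bearing carbon C9)
Conditions: 11 (3 equiv), toluene, BHT (cat.), solid K2CO3 (acid scavenger), sealed tube, 90 °C
Reagents that add atoms: none
Why: Concerted but asynchronous thermal [4+2] cycloaddition (Diels–Alder) in which the enol-ether terminus C7 of the diene C7=C6–C5=C10 bonds first to the electrophilic central allene carbon C8 and C10 then closes onto the ester-bearing C9, the remote allene double bond remaining as the exocyclic C8=C17 methylene. The closest known reaction type is the Diels–Alder addition of 2-alkoxy or 2-silyloxy dienes, and of 1-vinyl-2,6,6-trimethylcyclohexene-type dienes, to allenic and acetylenic esters. Ring B is the only ring closed, as a six-membered carbocycle by intermolecular suprafacial [4+2] addition. The quaternary C10 is controlled by the C19 methyl on C4, which stands perpendicular to the flat bicyclic diene and screens its beta face, so the dienophile adds to the alpha face and C20 ends up cis to C19, whereas C9 is not relied on here and is set in step 9. The step needs regioselectivity (C7 to C8, C10 to C9) and periselectivity for the conjugated allene bond: the C6 oxygen puts the largest HOMO coefficient on C7, which matches the largest LUMO coefficient on the central allenoate carbon, and conjugation with the ester activates C8=C9 over C8=C17. Reactivity at the fully substituted terminus C10 is secured by the five-membered ring that holds the diene s-cis.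

Step 9
Reactants: 12 tricyclic enol ether ester (C9 epimers)
Product: 14 ethyl (2aR,5aR,6S)-2a,5a-dimethyl-7-methylidene-2a,3,4,5,5a,6,7,8-octahydro-2H-naphtho[1,8-bc]furan-6-carboxylate (9-beta ester carrying H9 alpha), via lithium dienolate 13 (not isolated)
Conditions: LDA, THF, −78 °C; then AcOH in THF, −78 °C
Reagents that add atoms: none
Why: Stereoconvergent kinetic alpha-protonation of an extended ester enolate, in which either C9 epimer gives the same dienolate (C11–C9–C8–C17) that is protonated at C9 (the alpha carbon, so the exocyclic methylene is kept) from the alpha face, away from the pseudo-axial C20 methyl on C10, setting H9 alpha and the ester beta.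

Step 10
Reactants: 14 9-beta ester
Product: 15 [(2aR,5aR,6S)-2a,5a-dimethyl-7-methylidene-2a,3,4,5,5a,6,7,8-octahydro-2H-naphtho[1,8-bc]furan-6-yl]methanol (C11 alcohol)
Conditions: LiAlH4, Et2O, 0 °C; NaOH/H2O work-up
Reagents that add atoms: none
Why: LiAlH4 reduction of the ester to the C11 alcohol, the enol ether and the isolated methylene being inert to hydride and the basic work-up keeping the enol ether intact.

Step 11
Reactants: 15 C11 alcohol
Product: 17 trimethyl{4-[(2aR,5aR,6S)-2a,5a-dimethyl-7-methylidene-2a,3,4,5,5a,6,7,8-octahydro-2H-naphtho[1,8-bc]furan-6-yl]but-1-yn-1-yl}silane, via C11 triflate 16 (not isolated)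
Conditions: Tf2O, 2,6-di-tert-butyl-4-methylpyridine, CH2Cl2, −78 °C; then transferred to LiCH2C≡CSiMe3 (3 equiv, from 1-(trimethylsilyl)propyne and n-BuLi, THF, −78 °C), −78 to −40 °C (one equivalent of the lithium reagent is consumed by the pyridinium triflate)
Reagents that add atoms: 1-(trimethylsilyl)propyne CC#C[Si](C)(C)C
Why: SN2 alkylation of a propargylic organolithium by a primary triflate (lithiated 1-(trimethylsilyl)propyne reacts at its CH2 terminus) forms C11–C12 at a temperature where E2 loss of the allylic H9 should be slow, and C9 is not touched.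

Step 12
Reactants: 17 silyl alkyne
Product: 19 (4R,5R,9S,10R)-9-(but-3-yn-1-yl)-4-(hydroxymethyl)-4,10-dimethyl-8-methylidenedecalin-6-one (trans-fused hydroxy ketone), via terminal alkyne 18 (not isolated)
Conditions: K2CO3, MeOH, rt, concentrated; then 0.1 M HCl, THF–H2O, 0 °C, short contact, NaHCO3 quench
Reagents that add atoms: water O
Why: Base-mediated protiodesilylation of the alkynylsilane is followed by acid hydrolysis of the cyclic enol ether, which is protonated at C5 from the alpha face (the beta face carries the axial C19 and C20 methyls) to release O-18 and give the trans-decalin ketone, the cold dilute acid being chosen so that the C8=C17 alkene does not move into conjugation with the new C6 carbonyl.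

Step 13
Reactants: 19 hydroxy ketone alkyne
Product: 20 (4R,5R,6S,9S,10R)-9-(but-3-yn-1-yl)-4-(hydroxymethyl)-4,10-dimethyl-8-methylidenedecalin-6-ol (equatorial 6-alpha hydroxyl)
Conditions: SmI2 (3 equiv), THF, H2O, 0 °C to rt
Reagents that add atoms: none
Why: Single-electron (dissolving-metal-type) ketone reduction in which the ketyl and organosamarium intermediates place oxygen in the less hindered equatorial position, so the thermodynamically preferred 6-alpha alcohol should form, whereas hydride reagents would attack from the alpha face and give the axial 6-beta epimer, and the terminal alkyne and the methylene are not reduced.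

Step 14
Reactants: 20 diol alkyne
Product: 22 (2E)-5-[(4R,5R,6S,9S,10R)-6-hydroxy-4-(hydroxymethyl)-4,10-dimethyl-8-methylidenedecalin-9-yl]-3-methylpent-2-en-1-ol (allylic triol), via alkenylalane 21 (not isolated)
Conditions: Me3Al (4 equiv), Cp2ZrCl2 (0.3 equiv), CH2Cl2, 0 °C to rt; then (CH2O)n (excess), THF, rt; aqueous potassium sodium tartrate
Reagents that add atoms: trimethylaluminium C[Al](C)C; formaldehyde (as paraformaldehyde) C=O
Why: Negishi zirconium-catalysed carboalumination of the terminal alkyne (syn addition, methyl to C13) and hydroxymethylation of the alkenylalane with formaldehyde give the (E)-trisubstituted allylic alcohol, the two hydroxyls being carried as aluminium alkoxides.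

Step 15
Reactants: 22 allylic triol
Product: 23 (2E)-5-[(4R,5R,6S,9S,10R)-6-hydroxy-4-(hydroxymethyl)-4,10-dimethyl-8-methylidenedecalin-9-yl]-3-methylpent-2-enal (dihydroxy enal)
Conditions: activated MnO2, CH2Cl2, rt
Reagents that add atoms: none
Why: MnO2 oxidises only the allylic alcohol at C15 and leaves the saturated primary and secondary hydroxyls untouched, giving the (E)-enal.

Step 16
Reactants: 24 4-methylfuran-2(5H)-one
Product: 25 trimethyl[(4-methylfuran-2-yl)oxy]silane
Conditions: TMSOTf, Et3N, Et2O, 0 °C; distillation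
Reagents that add atoms: trimethylsilyl trifluoromethanesulfonate C[Si](C)(C)OS(=O)(=O)C(F)(F)F
Why: Soft enolisation and O-silylation of the butenolide give the 2-silyloxyfuran nucleophile.

Step 17
Reactants: 23 dihydroxy enal; 25 trimethyl[(4-methylfuran-2-yl)oxy]silane
Product: 28 the target CNP0221530.1 (4R,5R,6S,9S,10R,13E,15S,16S), via bis-silyl ether 26 (not isolated), via silylated aldol adduct 27 (not isolated)
Conditions: HMDS, TMSCl (cat.), CH2Cl2, rt, volatiles removed; Ti(OiPr)4 (20 mol%) and (R)-BINOL (20 mol%), 25 (1.5 equiv), Et2O, −20 °C; then 0.1 M HCl, THF, 0 °C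
Reagents that add atoms: none
Why: Catalytic asymmetric vinylogous Mukaiyama aldol addition of a 2-silyloxyfuran to an aldehyde, in which the furan reacts at its C5 through an open transition state that should favour the threo (15S,16S) adduct, the Ti(OiPr)4/BINOL Lewis acid is to direct attack to the Re face of the aldehyde (15S and with it 16S; (R)-BINOL is the working choice, its antipode if a model enal shows the opposite sense), and the transient trimethylsilyl ethers fall off in the cold dilute acid work-up.

**Compound list**

1 | ethyl 2-oxocyclohexane-1-carboxylate | CCOC(=O)C1CCCCC1=O | starting material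
2 | L-valine tert-butyl ester | CC(C)[C@H](N)C(=O)OC(C)(C)C | starting material
3 | ethyl 2-{[(2S)-1-tert-butoxy-3-methyl-1-oxobutan-2-yl]amino}cyclohex-1-ene-1-carboxylate | CCOC(=O)C1=C(N[C@@H](C(C)C)C(=O)OC(C)(C)C)CCCC1 | intermediate
4 | ethyl (1R)-2-{[(2S)-1-tert-butoxy-3-methyl-1-oxobutan-2-yl]imino}-1-methylcyclohexane-1-carboxylate (alkylated imine) | CCOC(=O)[C@]1(C)CCCCC1=N[C@@H](C(C)C)C(=O)OC(C)(C)C | intermediate
5 | ethyl (1R)-1-methyl-2-oxocyclohexane-1-carboxylate | CCOC(=O)[C@]1(C)CCCCC1=O | intermediate
6 | ethyl (1R)-1,3-dimethyl-2-oxocyclohexane-1-carboxylate (C3 epimers) | CCOC(=O)[C@]1(C)CCCC(C)C1=O | intermediate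
7 | ethyl (1R)-1,3-dimethyl-2-{[(trifluoromethyl)sulfonyl]oxy}cyclohex-2-ene-1-carboxylate | CCOC(=O)[C@]1(C)CCCC(C)=C1OS(=O)(=O)C(F)(F)F | intermediate
8 | [(1S)-1,3-dimethyl-2-{[(trifluoromethyl)sulfonyl]oxy}cyclohex-2-en-1-yl]methanol | OC[C@]1(C)CCCC(C)=C1OS(=O)(=O)C(F)(F)F | intermediate
9 | (3aR)-3a,7-dimethyl-3a,4,5,6-tetrahydro-2-benzofuran-1(3H)-one | O=C1OC[C@]2(C)CCCC(C)=C12 | intermediate
10 | (3aR)-3a,7-dimethyl-1-methylidene-1,3,3a,4,5,6-hexahydro-2-benzofuran | C=C1OC[C@]2(C)CCCC(C)=C12 | intermediate
11 | ethyl buta-2,3-dienoate | C=C=CC(=O)OCC | starting material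
12 | ethyl (2aR,5aR)-2a,5a-dimethyl-7-methylidene-2a,3,4,5,5a,6,7,8-octahydro-2H-naphtho[1,8-bc]furan-6-carboxylate (C9 epimers) | CCOC(=O)C1C(=C)CC2=C3[C@]1(C)CCC[C@@]3(C)CO2 | intermediate
13 | lithium dienolate of 12 | CCOC(O[Li])=C1C(=C)CC2=C3[C@]1(C)CCC[C@@]3(C)CO2 | intermediate
14 | ethyl (2aR,5aR,6S)-2a,5a-dimethyl-7-methylidene-2a,3,4,5,5a,6,7,8-octahydro-2H-naphtho[1,8-bc]furan-6-carboxylate | CCOC(=O)[C@H]1C(=C)CC2=C3[C@]1(C)CCC[C@@]3(C)CO2 | intermediate
15 | [(2aR,5aR,6S)-2a,5a-dimethyl-7-methylidene-2a,3,4,5,5a,6,7,8-octahydro-2H-naphtho[1,8-bc]furan-6-yl]methanol | OC[C@H]1C(=C)CC2=C3[C@]1(C)CCC[C@@]3(C)CO2 | intermediate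
16 | trifluoromethanesulfonate of the C11 alcohol (C11 triflate) | O=S(=O)(OC[C@H]1C(=C)CC2=C3[C@]1(C)CCC[C@@]3(C)CO2)C(F)(F)F | intermediate
17 | trimethyl{4-[(2aR,5aR,6S)-2a,5a-dimethyl-7-methylidene-2a,3,4,5,5a,6,7,8-octahydro-2H-naphtho[1,8-bc]furan-6-yl]but-1-yn-1-yl}silane | C[Si](C)(C)C#CCC[C@H]1C(=C)CC2=C3[C@]1(C)CCC[C@@]3(C)CO2 | intermediate
18 | (2aR,5aR,6S)-6-(but-3-yn-1-yl)-2a,5a-dimethyl-7-methylidene-2a,3,4,5,5a,6,7,8-octahydro-2H-naphtho[1,8-bc]furan (terminal alkyne) | C#CCC[C@H]1C(=C)CC2=C3[C@]1(C)CCC[C@@]3(C)CO2 | intermediate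
19 | (4R,5R,9S,10R)-9-(but-3-yn-1-yl)-4-(hydroxymethyl)-4,10-dimethyl-8-methylidenedecalin-6-one (trans-fused; 4-alpha CH2OH; H5 and H9 alpha) | C=C1CC(=O)[C@H]2[C@](C)(CO)CCC[C@]2(C)[C@H]1CCC#C | intermediate
20 | (4R,5R,6S,9S,10R)-9-(but-3-yn-1-yl)-4-(hydroxymethyl)-4,10-dimethyl-8-methylidenedecalin-6-ol | C=C1C[C@H](O)[C@H]2[C@](C)(CO)CCC[C@]2(C)[C@H]1CCC#C | intermediate
21 | (E)-alkenyl(dimethyl)alane from the diol alkyne, both hydroxyls as dimethylaluminium alkoxides | C=C1C[C@H](O[Al](C)C)[C@H]2[C@](C)(CO[Al](C)C)CCC[C@]2(C)[C@H]1CC/C(C)=C/[Al](C)C | intermediate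
22 | (2E)-5-[(4R,5R,6S,9S,10R)-6-hydroxy-4-(hydroxymethyl)-4,10-dimethyl-8-methylidenedecalin-9-yl]-3-methylpent-2-en-1-ol | C=C1C[C@H](O)[C@H]2[C@](C)(CO)CCC[C@]2(C)[C@H]1CC/C(C)=C/CO | intermediate
23 | (2E)-5-[(4R,5R,6S,9S,10R)-6-hydroxy-4-(hydroxymethyl)-4,10-dimethyl-8-methylidenedecalin-9-yl]-3-methylpent-2-enal | C=C1C[C@H](O)[C@H]2[C@](C)(CO)CCC[C@]2(C)[C@H]1CC/C(C)=C/C=O | intermediate
24 | 4-methylfuran-2(5H)-one | CC1=CC(=O)OC1 | starting material
25 | trimethyl[(4-methylfuran-2-yl)oxy]silane | Cc1coc(O[Si](C)(C)C)c1 | intermediate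
26 | bis(trimethylsilyl) ether of the dihydroxy enal (O-6 and O-18 silylated) | C=C1C[C@H](O[Si](C)(C)C)[C@H]2[C@](C)(CO[Si](C)(C)C)CCC[C@]2(C)[C@H]1CC/C(C)=C/C=O | intermediate
27 | tris(trimethylsilyl) ether of the target (O-6, O-15 and O-18 silylated) | C=C1C[C@H](O[Si](C)(C)C)[C@H]2[C@](C)(CO[Si](C)(C)C)CCC[C@]2(C)[C@H]1CC/C(C)=C/[C@H](O[Si](C)(C)C)[C@H]1OC(=O)C=C1C | intermediate
28 | CNP0221530.1 | C=C1C[C@H](O)[C@H]2[C@](C)(CO)CCC[C@]2(C)[C@H]1CC/C(C)=C/[C@H](O)[C@H]1OC(=O)C=C1C | target

**Step count**

Total: 17 steps. Longest linear sequence: 16 steps (steps 1–15 and 17).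

**Steps most likely to fail**

Step 8. The cycloaddition may be too slow at the fully substituted diene terminus C10, so that the acid-sensitive diene hydrolyses or the allenoate oligomerises first; facial selectivity may also be incomplete. The fallback changes from a thermal ester cycloaddition to a chelation-activated, Lewis-acid-catalysed one. It sets out from 11 and 10 and returns at 12. Compound 11 is saponified (LiOH, THF/H2O) to buta-2,3-dienoic acid F1. F1 is N-acylated onto 1,3-oxazolidin-2-one (DCC, DMAP, CH2Cl2) to give 3-(buta-2,3-dienoyl)-1,3-oxazolidin-2-one F2. Diene 10 and F2 are combined with Cu(OTf)2 and (S,S)-tert-butyl-bis(oxazoline) ligand (10 mol%) in CH2Cl2 at −40 °C; two-point binding activates the dienophile and the chiral ligand can reinforce alpha-face addition. This should give the imide cycloadduct F3. EtOMgBr (from EtMgBr and EtOH, THF, 0 °C) converts F3 into the ethyl ester 12.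

Step 11. The primary triflate may lose the allylic H9 by E2 elimination under the basic organolithium, or ionise before substitution. The fallback reverses the polarity at C11 (Julia-type sulfone alkylation). It sets out from 15 and returns at 17. Alcohol 15 is converted (TsCl, pyridine, DMAP) into the C11 tosylate F4. The non-basic sulfinate nucleophile (PhSO2Na, Bu4NI cat., DMF, 80 °C) gives the C11 phenyl sulfone F5. Deprotonation (n-BuLi, THF, −78 °C) and alkylation with 3-bromo-1-(trimethylsilyl)prop-1-yne give the alkylated sulfone F6. Reductive desulfonylation (Na/Hg, Na2HPO4, MeOH/THF, −20 °C) gives 17.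

Step 17. The aldol may proceed with the wrong relative topicity, giving mainly the erythro adduct, even if the catalyst controls the face of the furan. The fallback sets C15 by a reagent-controlled ketone reduction instead of in the aldol. It sets out from 23 and 25 and returns at 28. Under the conditions of step 17, with the BINOL antipode that gives 16S, the erythro adduct, the (15R,16S) 15-epimer of the target F7, is collected. MnO2 (CH2Cl2, rt) oxidises its allylic C15 hydroxyl under neutral conditions to the 15-oxo compound F8, which is reduced at once because C16 next to the ketone can epimerise. CBS reduction ((S)-2-methyl-CBS-oxazaborolidine, catecholborane, toluene, −78 °C; alkenyl as the large group, hydride to the Re face of C15) gives 28.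

**Further compounds**

F1 | step 8 | buta-2,3-dienoic acid | C=C=CC(=O)O
F2 | step 8 | 3-(buta-2,3-dienoyl)-1,3-oxazolidin-2-one | C=C=CC(=O)N1CCOC1=O
F3 | step 8 | 3-{[(2aR,5aR)-2a,5a-dimethyl-7-methylidene-2a,3,4,5,5a,6,7,8-octahydro-2H-naphtho[1,8-bc]furan-6-yl]carbonyl}-1,3-oxazolidin-2-one (C9 epimers) | O=C(C1C(=C)CC2=C3[C@]1(C)CCC[C@@]3(C)CO2)N1CCOC1=O
F4 | step 11 | 4-methylbenzenesulfonate of the C11 alcohol (C11 tosylate) | Cc1ccc(cc1)S(=O)(=O)OC[C@H]1C(=C)CC2=C3[C@]1(C)CCC[C@@]3(C)CO2
F5 | step 11 | C11 phenyl sulfone | O=S(=O)(C[C@H]1C(=C)CC2=C3[C@]1(C)CCC[C@@]3(C)CO2)c1ccccc1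
F6 | step 11 | C11-alkylated phenyl sulfone (C11 epimers) | C[Si](C)(C)C#CCC([C@H]1C(=C)CC2=C3[C@]1(C)CCC[C@@]3(C)CO2)S(=O)(=O)c1ccccc1
F7 | step 17 | (15R,16S) 15-epimer of the target | C=C1C[C@H](O)[C@H]2[C@](C)(CO)CCC[C@]2(C)[C@H]1CC/C(C)=C/[C@@H](O)[C@H]1OC(=O)C=C1C
F8 | step 17 | 15-oxo compound (16S) | C=C1C[C@H](O)[C@H]2[C@](C)(CO)CCC[C@]2(C)[C@H]1CC/C(C)=C/C(=O)[C@H]1OC(=O)C=C1C
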